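1. The ratio D, the constants that drain dissolved starting material over the dissolution coefficient, is 1.15 in this flask. The drain constants are the rate constant to intermediate B plus the rate constant to intermediate A times the starting reagent, which treats that second path as pseudo-first-order.

solid substrate 0.80 M; reagent 0.960 M; time 25 min

    solid substrate ⇌ starting material, rate k1*(cs1 - [starting material]) while solid is left; crystals form when [starting material] > cs1 (cs1 = 0.11 M, k1 = 0.0075 /s)
    starting material ⇌ intermediate B (K2 = 50, k2 = 0.0063 /s)
    reagent + intermediate A → side product (k3 = 0.021 /M/s)
    starting material + reagent ⇌ intermediate A (K4 = 0.34 /M, k4 = 0.0024 /M/s)
    intermediate B → target (k5 = 0.013 /s)

- the target standing at 25 min, as a percentage of the solid substrate charged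
- concentration of starting material in solution at 25 min, in percent of saturation

- solid, in amounts per volume of the solution: solid substrate
- at the start none of the solid substrate is in solution
- starting material means what is dissolved; the solid is not counted in it
- run time (flask): 25 min

2. The bench rule says a stirred slurry stays saturated while solid is left, which puts starting material at 0.11 M. Held there, the path to intermediate B would carry 130% of the charge in 25 min, more than was charged. The rule needs D well below 1, and this flask stands above 1.

3. So I balance dissolution against drain, counting both drains forward. The dissolved level then stands at the saturation fraction f, the dissolution coefficient over itself plus the drain constants: 46.6% of saturation.

4. At that level, dissolving delivers 82.6% of the charge by 25 min, less than the charge, so in my reckoning solid remains and the balance lasts to the end.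

5. Counting lifetimes, the lag is that of intermediate B plus that of the dissolved level, 2.32 min. Target then forms at the rate constant to intermediate B times f times solubility for the remaining time, which gives me 54.9%.

6. The forecast says 57% for the target and 49% of saturation, with “dissolution balances drain through both pathways”. Both its numbers stand above mine.

7. The simulation gives this flask 57.4% of target and 50.1% of saturation at 25 min, against my f of 46.6%, and at that time starting material has a forward half-life of 1.8 min toward intermediate B, shorter than the 6.5 min toward intermediate A, each by the forward rate of its own step alone. In a neighbouring flask, with the same solid substrate and time but 0.24 M of reagent, f comes to 52.2%, and that flask stands at 53.9% of saturation at 25 min, with side product at 2.09% of the solid substrate charged and target at 62.3%.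

Its constants come from no measurement; what happens was integrated by code.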